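**Retrosynthetic overview**
1. Target 29 ⇐ ketone 24 by oxygen functionalisation only: desilylation, two tiglates, enolate hydroxylation trans to the side chain, acetate.
2. 24 ⇐ ring fragment 10 + side-chain fragment 19: an alkoxide-directed conjugate addition forms the ring-to-side-chain C–C bond cis to the ring hydroxyl.
3. 10 ⇐ hydroxy enone 6 (hydroxyl-directed epoxidation, then selenoxide dehydrogenation); 6 ⇐ acyclic dienone 5 by ring-closing metathesis; 5 ⇐ lactone 1.
4. 19 ⇐ ynal 11: Brown allylation, cross-metathesis to the prenyl group, hydroalumination–iodination, Shi epoxidation.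
5. Ring order: cyclohexene ring (step 4), then ring epoxide (step 5); the side-chain epoxide is made separately on fragment 19 (step 12) before the union.

Assumption: lactone 1 (from L-glutamic acid) and ynal 11 are bought; reagents that only deliver atoms are given with SMILES in the steps and are not numbered.

**Ring fragment (steps 1–6)**

Step 1
Reactants: 1 (5S)-5-(hydroxymethyl)oxolan-2-one
Product: 2 (2S)-5-oxooxolane-2-carbaldehyde
Conditions: PhI(OAc)2, TEMPO (10 mol %), CH2Cl2, rt; used crude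
Reagents that add atoms: none
Why: Oxoammonium (TEMPO) oxidation of the primary alcohol stops at the aldehyde under anhydrous conditions and leaves the lactone and the stereocentre untouched.

Step 2
Reactants: 2 (2S)-5-oxooxolane-2-carbaldehyde
Product: 3 (5S)-5-ethenyloxolan-2-one
Conditions: Ph3PCH3Br, KN(SiMe3)2, THF, −78 to 0 °C
Reagents that add atoms: methyltriphenylphosphonium bromide, C[P+](c1ccccc1)(c1ccccc1)c1ccccc1.[Br-]
Why: Wittig methylenation at low temperature converts the aldehyde into the vinyl group faster than the α-oxygenated centre can epimerise, so the S configuration is kept.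

Step 3
Reactants: 3 (5S)-5-ethenyloxolan-2-one
Product: 5 (6S)-6-hydroxy-2-methylocta-1,7-dien-3-one, via lithium lactolate 4 (not isolated)
Conditions: CH2=C(CH3)Br, t-BuLi (2 equiv), Et2O, −78 °C; add to 3, THF, −78 °C; AcOH, −78 °C
Reagents that add atoms: 2-bromopropene, C=C(C)Br
Why: 1,2-Addition of an alkenyllithium to a γ-lactone gives a tetrahedral lactolate that is stable at −78 °C, so only one equivalent adds and the γ-hydroxy enone is released on quench.

Step 4
Reactants: 5 (6S)-6-hydroxy-2-methylocta-1,7-dien-3-one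
Product: 6 (4S)-4-hydroxy-2-methylcyclohex-2-en-1-one
Conditions: second-generation Hoveyda–Grubbs catalyst (H2IMes)Cl2Ru=CH(C6H4-2-O-i-Pr) (5 mol %), CH2Cl2 (0.005 M), 40 °C
Reagents that add atoms: none
Why: Ring-closing metathesis between the vinyl carbinol and the 2-propenyl ketone closes the six-membered ring as the trisubstituted enone with loss of ethene, the carbinol centre being unaffected.

Step 5
Reactants: 6 (4S)-4-hydroxy-2-methylcyclohex-2-en-1-one
Product: 7 (1S,5S,6S)-5-hydroxy-1-methyl-7-oxabicyclo[4.1.0]heptan-2-one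
Conditions: t-BuOOH (decane), benzyltrimethylammonium hydroxide (Triton B, 0.1 equiv), THF, 0 °C
Reagents that add atoms: tert-butyl hydroperoxide, CC(C)(C)OO
Why: Weitz–Scheffer nucleophilic epoxidation in which the free γ-hydroxyl hydrogen-bonds the peroxide anion and delivers it to its own face, setting both epoxide carbons cis to the hydroxyl.

Step 6
Reactants: 7 (1S,5S,6S)-5-hydroxy-1-methyl-7-oxabicyclo[4.1.0]heptan-2-one
Product: 10 (1S,5S,6S)-5-hydroxy-1-methyl-7-oxabicyclo[4.1.0]hept-3-en-2-one, via dilithium enolate 8 (not isolated), via α-phenylselanyl ketone 9 (not isolated)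
Conditions: LiN(i-Pr)2 (2.2 equiv), THF, −78 °C; PhSeBr; AcOH; then 30% H2O2, pyridine, CH2Cl2, 0 °C to rt
Reagents that add atoms: none
Why: The ketone can enolise only toward its CH2 (the other α-carbon is the quaternary epoxide carbon), so α-selenenylation and syn selenoxide elimination (Reich) give the enone without touching the three stereocentres.

**Side-chain fragment (steps 7–12)**

Step 7
Reactants: 11 3-(trimethylsilyl)prop-2-ynal
Product: 13 (3S)-1-(trimethylsilyl)hex-5-en-1-yn-3-ol, via borinate ester 12 (not isolated)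
Conditions: (−)-Ipc2BOMe, CH2=CHCH2MgBr, Et2O, 0 °C to rt; 11, −78 °C; then NaOH, 30% H2O2
Reagents that add atoms: allylmagnesium bromide, C=CC[Mg]Br
Why: Brown asymmetric allylboration through a chair Zimmerman–Traxler transition state; the isopinocampheyl groups derived from (+)-α-pinene direct allyl transfer to the aldehyde face that gives the S carbinol.

Step 8
Reactants: 13 (3S)-1-(trimethylsilyl)hex-5-en-1-yn-3-ol
Product: 14 (3S)-6-methyl-1-(trimethylsilyl)hept-5-en-1-yn-3-ol
Conditions: second-generation Grubbs catalyst (H2IMes)(PCy3)Cl2Ru=CHPh (3 mol %), 2-methylbut-2-ene/CH2Cl2, 40 °C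
Reagents that add atoms: 2-methylbut-2-ene, CC=C(C)C
Why: Olefin cross-metathesis with excess 2-methylbut-2-ene converts the terminal vinyl group into the prenyl-type trisubstituted alkene (propene is lost) while the silyl-capped alkyne stays inert.

Step 9
Reactants: 14 (3S)-6-methyl-1-(trimethylsilyl)hept-5-en-1-yn-3-ol
Product: 15 tert-butyl(dimethyl){[(3S)-6-methyl-1-(trimethylsilyl)hept-5-en-1-yn-3-yl]oxy}silane
Conditions: TBSCl, imidazole, DMF, rt
Reagents that add atoms: tert-butyldimethylsilyl chloride, CC(C)(C)[Si](C)(C)Cl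
Why: Standard imidazole-promoted O-silylation protects the carbinol as an ether that tolerates the organometallic steps ahead.

Step 10
Reactants: 15 tert-butyl(dimethyl){[(3S)-6-methyl-1-(trimethylsilyl)hept-5-en-1-yn-3-yl]oxy}silane
Product: 16 tert-butyl(dimethyl){[(3S)-6-methylhept-5-en-1-yn-3-yl]oxy}silane
Conditions: K2CO3 (cat.), MeOH, rt
Reagents that add atoms: none
Why: Methoxide-mediated protodesilylation cleaves only the alkynyl C–Si bond, the silyl ether being stable to these conditions.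

Step 11
Reactants: 16 tert-butyl(dimethyl){[(3S)-6-methylhept-5-en-1-yn-3-yl]oxy}silane
Product: 18 tert-butyl{[(3S)-2-iodo-6-methylhepta-1,5-dien-3-yl]oxy}dimethylsilane, via alkenylalane 17 (not isolated)
Conditions: Ni(dppp)Cl2 (3 mol %), i-Bu2AlH (1.3 equiv), THF, 0 to 22 °C; then I2, THF, −78 to 0 °C
Reagents that add atoms: iodine, II
Why: Nickel-catalysed α-selective (Markovnikov) hydroalumination of the terminal alkyne places aluminium on the internal carbon, and iodinolysis of the C–Al bond gives the 2-iodo-1-alkene.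

Step 12
Reactants: 18 tert-butyl{[(3S)-2-iodo-6-methylhepta-1,5-dien-3-yl]oxy}dimethylsilane
Product: 19 tert-butyl({(2S)-1-[(2R)-3,3-dimethyloxiran-2-yl]-3-iodobut-3-en-2-yl}oxy)dimethylsilane
Conditions: D-fructose-derived Shi ketone (0.3 equiv), KHSO5 (as Oxone), K2CO3, Bu4NHSO4, MeCN/CH2(OMe)2/aq. Na2B4O7 buffer (pH 10.5), 0 °C
Reagents that add atoms: potassium peroxymonosulfate, [K+].[O-]S(=O)(=O)OO
Why: Shi asymmetric epoxidation: the chiral dioxirane attacks only the electron-rich trisubstituted alkene (the iodoalkene is deactivated) through a spiro transition state that gives the R oxirane carbon under catalyst control.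

**Union and end game (steps 13–17)**

Step 13
Reactants: 19 (the epoxy alkenyl iodide) and 10 (1S,5S,6S)-5-hydroxy-1-methyl-7-oxabicyclo[4.1.0]hept-3-en-2-one
Product: 24 (1S,4R,5S,6S)-4-[(3S)-3-{[tert-butyl(dimethyl)silyl]oxy}-4-[(2R)-3,3-dimethyloxiran-2-yl]but-1-en-2-yl]-5-hydroxy-1-methyl-7-oxabicyclo[4.1.0]heptan-2-one, via alkenyllithium 20 (not isolated), via alkenylmagnesium bromide 21 (not isolated), via bromomagnesium alkoxide 22 (not isolated), via magnesium enolate 23 (not isolated)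
Conditions: 19 (1.6 equiv), t-BuLi (3.2 equiv), Et2O, −78 °C; MgBr2·OEt2, −78 °C; separately 10, MeMgBr (1.0 equiv), THF, −78 °C; combine, −78 to −30 °C; aq. NH4Cl
Reagents that add atoms: none
Why: Ligand-assisted (alkoxide-directed) conjugate addition of a Grignard reagent: the magnesium alkoxide next to the β-carbon delivers the alkenyl group to its own face, so the new C–C bond is cis to the ring oxygen (4R), and the enone has no enolisable α′-hydrogen to interfere.

Step 14
Reactants: 24 (the silyl-protected hydroxy ketone from step 13)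
Product: 25 (1S,4R,5S,6S)-4-{(3S)-4-[(2R)-3,3-dimethyloxiran-2-yl]-3-hydroxybut-1-en-2-yl}-5-hydroxy-1-methyl-7-oxabicyclo[4.1.0]heptan-2-one
Conditions: Bu4NF, AcOH (1:1), THF, 0 °C to rt
Reagents that add atoms: none
Why: Buffered fluoride desilylation frees the allylic hydroxyl without opening either epoxide and without a retro-aldol pathway, since neither hydroxyl is β to the ketone.

Step 15
Reactants: 25 (the diol from step 14)
Product: 26 (1S,2S,3R,6S)-3-[(3S)-4-[(2R)-3,3-dimethyloxiran-2-yl]-3-{[(2E)-2-methylbut-2-enoyl]oxy}but-1-en-2-yl]-6-methyl-5-oxo-7-oxabicyclo[4.1.0]heptan-2-yl (2E)-2-methylbut-2-enoate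
Conditions: tigloyl chloride (3 equiv), DMAP, Et3N, CH2Cl2, 0 °C to rt
Reagents that add atoms: (E)-2-methylbut-2-enoyl chloride (tigloyl chloride), C/C=C(\C)C(=O)Cl
Why: DMAP-catalysed acylation esterifies both secondary hydroxyls in one operation with retention at carbon, and the E (tiglate) geometry is the stable one.

Step 16
Reactants: 26 (the bis-tiglate ketone from step 15)
Product: 28 (1S,2S,3S,4S,6S)-3-[(3S)-4-[(2R)-3,3-dimethyloxiran-2-yl]-3-{[(2E)-2-methylbut-2-enoyl]oxy}but-1-en-2-yl]-4-hydroxy-6-methyl-5-oxo-7-oxabicyclo[4.1.0]heptan-2-yl (2E)-2-methylbut-2-enoate, via potassium enolate 27 (not isolated)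
Conditions: KN(SiMe3)2 (1.1 equiv), THF, −78 °C; 2-(phenylsulfonyl)-3-phenyloxaziridine, −78 °C; AcOH
Reagents that add atoms: 2-(phenylsulfonyl)-3-phenyloxaziridine, O=S(=O)(c1ccccc1)N1OC1c1ccccc1
Why: Davis oxaziridine hydroxylation of the only possible ketone enolate occurs anti to the bulky neighbouring alkenyl substituent, giving the hydroxyl trans to the side chain (4S).

Step 17
Reactants: 28 (the α-hydroxy ketone from step 16)
Product: 29 (1S,2S,3R,4S,6S)-4-(acetyloxy)-3-[(3S)-4-[(2R)-3,3-dimethyloxiran-2-yl]-3-{[(2E)-2-methylbut-2-enoyl]oxy}but-1-en-2-yl]-6-methyl-5-oxo-7-oxabicyclo[4.1.0]heptan-2-yl (2E)-2-methylbut-2-enoate (CNP0407453.3)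
Conditions: Ac2O, DMAP (cat.), pyridine, CH2Cl2, 0 °C
Reagents that add atoms: acetic anhydride, CC(=O)OC(C)=O
Why: Mild DMAP-catalysed O-acetylation of the α-hydroxy ketone proceeds with retention and leaves the epoxides and tiglates intact.

**Compound list**
1 | (5S)-5-(hydroxymethyl)oxolan-2-one | O=C1CC[C@@H](CO)O1 | starting material
2 | (2S)-5-oxooxolane-2-carbaldehyde | O=C1CC[C@@H](C=O)O1 | intermediate
3 | (5S)-5-ethenyloxolan-2-one | O=C1CC[C@@H](C=C)O1 | intermediate
4 | lithium (5S)-5-ethenyl-2-(prop-1-en-2-yl)oxolan-2-olate (both C2 epimers) | [Li+].[O-]C1(C(C)=C)CC[C@@H](C=C)O1 | intermediate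
5 | (6S)-6-hydroxy-2-methylocta-1,7-dien-3-one | C=C(C)C(=O)CC[C@H](O)C=C | intermediate
6 | (4S)-4-hydroxy-2-methylcyclohex-2-en-1-one | CC1=C[C@@H](O)CCC1=O | intermediate
7 | (1S,5S,6S)-5-hydroxy-1-methyl-7-oxabicyclo[4.1.0]heptan-2-one (hydroxyl cis to the epoxide oxygen) | O=C1CC[C@H](O)[C@@H]2O[C@]12C | intermediate
8 | dilithium (1S,5S,6S)-1-methyl-7-oxabicyclo[4.1.0]hept-2-ene-2,5-bis(olate) (enolate-alkoxide of 7) | [Li+].[Li+].[O-]C1=CC[C@H]([O-])[C@@H]2O[C@]12C | intermediate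
9 | (1S,5S,6S)-5-hydroxy-1-methyl-3-(phenylselanyl)-7-oxabicyclo[4.1.0]heptan-2-one (both C3 epimers) | O=C1C([Se]c2ccccc2)C[C@H](O)[C@@H]3O[C@]13C | intermediate
10 | (1S,5S,6S)-5-hydroxy-1-methyl-7-oxabicyclo[4.1.0]hept-3-en-2-one | O=C1C=C[C@H](O)[C@@H]2O[C@]12C | intermediate
11 | 3-(trimethylsilyl)prop-2-ynal | C[Si](C)(C)C#CC=O | starting material
12 | (3S)-1-(trimethylsilyl)hex-5-en-1-yn-3-yl diisopinocampheylborinate (isopinocampheyl groups from (+)-α-pinene) | C[Si](C)(C)C#C[C@H](CC=C)OB([C@@H]1C[C@@H]2C[C@@H](C2(C)C)[C@H]1C)[C@@H]1C[C@@H]2C[C@@H](C2(C)C)[C@H]1C | intermediate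
13 | (3S)-1-(trimethylsilyl)hex-5-en-1-yn-3-ol | C[Si](C)(C)C#C[C@@H](O)CC=C | intermediate
14 | (3S)-6-methyl-1-(trimethylsilyl)hept-5-en-1-yn-3-ol | C[Si](C)(C)C#C[C@@H](O)CC=C(C)C | intermediate
15 | tert-butyl(dimethyl){[(3S)-6-methyl-1-(trimethylsilyl)hept-5-en-1-yn-3-yl]oxy}silane | C[Si](C)(C)C#C[C@@H](O[Si](C)(C)C(C)(C)C)CC=C(C)C | intermediate
16 | tert-butyl(dimethyl){[(3S)-6-methylhept-5-en-1-yn-3-yl]oxy}silane | C#C[C@@H](O[Si](C)(C)C(C)(C)C)CC=C(C)C | intermediate
17 | {(3S)-3-{[tert-butyl(dimethyl)silyl]oxy}-6-methylhepta-1,5-dien-2-yl}bis(2-methylpropyl)alumane | C=C([Al](CC(C)C)CC(C)C)[C@@H](O[Si](C)(C)C(C)(C)C)CC=C(C)C | intermediate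
18 | tert-butyl{[(3S)-2-iodo-6-methylhepta-1,5-dien-3-yl]oxy}dimethylsilane | C=C(I)[C@@H](O[Si](C)(C)C(C)(C)C)CC=C(C)C | intermediate
19 | tert-butyl({(2S)-1-[(2R)-3,3-dimethyloxiran-2-yl]-3-iodobut-3-en-2-yl}oxy)dimethylsilane | C=C(I)[C@@H](O[Si](C)(C)C(C)(C)C)C[C@H]1OC1(C)C | intermediate
20 | {(3S)-3-{[tert-butyl(dimethyl)silyl]oxy}-4-[(2R)-3,3-dimethyloxiran-2-yl]but-1-en-2-yl}lithium | [Li]C(=C)[C@@H](O[Si](C)(C)C(C)(C)C)C[C@H]1OC1(C)C | intermediate
21 | bromo{(3S)-3-{[tert-butyl(dimethyl)silyl]oxy}-4-[(2R)-3,3-dimethyloxiran-2-yl]but-1-en-2-yl}magnesium | Br[Mg]C(=C)[C@@H](O[Si](C)(C)C(C)(C)C)C[C@H]1OC1(C)C | intermediate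
22 | bromomagnesium alkoxide of 10 (O–MgBr in place of O–H) | O=C1C=C[C@H](O[Mg]Br)[C@@H]2O[C@]12C | intermediate
23 | bis(bromomagnesium) enolate-alkoxide of 24 (BrMgO–C=CH enolate from the ketone and its ring CH2; BrMgO in place of the hydroxyl) | C=C([C@@H]1[C@H](O[Mg]Br)[C@@H]2O[C@]2(C)C(O[Mg]Br)=C1)[C@H](C[C@H]1OC1(C)C)O[Si](C)(C)C(C)(C)C | intermediate
24 | (1S,4R,5S,6S)-4-[(3S)-3-{[tert-butyl(dimethyl)silyl]oxy}-4-[(2R)-3,3-dimethyloxiran-2-yl]but-1-en-2-yl]-5-hydroxy-1-methyl-7-oxabicyclo[4.1.0]heptan-2-one | C=C([C@@H]1[C@H](O)[C@@H]2O[C@]2(C)C(=O)C1)[C@H](C[C@H]1OC1(C)C)O[Si](C)(C)C(C)(C)C | intermediate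
25 | (1S,4R,5S,6S)-4-{(3S)-4-[(2R)-3,3-dimethyloxiran-2-yl]-3-hydroxybut-1-en-2-yl}-5-hydroxy-1-methyl-7-oxabicyclo[4.1.0]heptan-2-one | C=C([C@@H]1[C@H](O)[C@@H]2O[C@]2(C)C(=O)C1)[C@H](C[C@H]1OC1(C)C)O | intermediate
26 | (1S,2S,3R,6S)-3-[(3S)-4-[(2R)-3,3-dimethyloxiran-2-yl]-3-{[(2E)-2-methylbut-2-enoyl]oxy}but-1-en-2-yl]-6-methyl-5-oxo-7-oxabicyclo[4.1.0]heptan-2-yl (2E)-2-methylbut-2-enoate | C=C([C@@H]1[C@H](OC(=O)/C(C)=C/C)[C@@H]2O[C@]2(C)C(=O)C1)[C@H](C[C@H]1OC1(C)C)OC(=O)/C(C)=C/C | intermediate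
27 | potassium enolate of 26 (KO–C=CH in the ring, from the ketone and its CH2; other centres as in 26) | [K+].C=C([C@@H]1[C@H](OC(=O)/C(C)=C/C)[C@@H]2O[C@]2(C)C([O-])=C1)[C@H](C[C@H]1OC1(C)C)OC(=O)/C(C)=C/C | intermediate
28 | (1S,2S,3S,4S,6S)-3-[(3S)-4-[(2R)-3,3-dimethyloxiran-2-yl]-3-{[(2E)-2-methylbut-2-enoyl]oxy}but-1-en-2-yl]-4-hydroxy-6-methyl-5-oxo-7-oxabicyclo[4.1.0]heptan-2-yl (2E)-2-methylbut-2-enoate | C=C([C@@H]1[C@H](OC(=O)/C(C)=C/C)[C@@H]2O[C@]2(C)C(=O)[C@H]1O)[C@H](C[C@H]1OC1(C)C)OC(=O)/C(C)=C/C | intermediate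
29 | (1S,2S,3R,4S,6S)-4-(acetyloxy)-3-[(3S)-4-[(2R)-3,3-dimethyloxiran-2-yl]-3-{[(2E)-2-methylbut-2-enoyl]oxy}but-1-en-2-yl]-6-methyl-5-oxo-7-oxabicyclo[4.1.0]heptan-2-yl (2E)-2-methylbut-2-enoate | C=C([C@@H]1[C@H](OC(=O)/C(C)=C/C)[C@@H]2O[C@]2(C)C(=O)[C@H]1OC(C)=O)[C@H](C[C@H]1OC1(C)C)OC(=O)/C(C)=C/C | target

**Step count and risks**

Total steps: 17 (six to ring fragment 10, six to side-chain fragment 19, five after their union). Longest linear sequence: 11 steps (1 → 10 → 29, or equally 11 → 19 → 29).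

Most likely to fail, first: step 13. The alkoxide-directed addition has to beat 1,2-addition to the ketone and the steric preference for the opposite face, and two epoxides must survive the magnesium salts. The fallback sets out from alkenyllithium 20 and enone 10 and comes back at 24. Lithium reagent 20 is quenched with 2-isopropoxy-4,4,5,5-tetramethyl-1,3,2-dioxaborolane to give the alkenyl pinacol boronate F1. This is added to unprotected 10 with [Rh(cod)OH]2 (monovalent rhodium, 3 mol %) in dioxane/water at 30 °C. The free hydroxyl binds rhodium and steers the alkenyl group to its own face, and protonation of the rhodium enolate gives ketone 24 directly.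

Second: step 5. The cis selectivity rests on hydroxyl guidance of a nucleophilic epoxidation and could be modest. The fallback sets out from 6 and comes back at 7. TBSCl/imidazole gives the silyl ether F2. Luche reduction (NaBH4, CeCl3·7H2O, MeOH, −78 °C), with hydride expected to add anti to the silyloxy group, gives mainly the 1,4-cis allylic alcohol F3. VO(acac)2/t-BuOOH epoxidation, now directed by the new allylic hydroxyl on an electron-rich alkene, gives the all-cis epoxy alcohol F4. Dess–Martin periodinane gives the silyl-protected epoxy ketone F5, and Bu4NF/AcOH returns 7.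

Third: step 6. Selenenylation of a dianion that carries a free alkoxide, followed by oxidation next to an epoxy ketone, may give low yields. The fallback sets out from 7 and comes back at 10. LiN(i-Pr)2 (2.2 equiv) and Me3SiCl give the bis(trimethylsilyl) compound F6 (silyl enol ether plus silyl ether). Saegusa–Ito oxidation with Pd(OAc)2 (divalent palladium, 1.05 equiv) in MeCN gives the silyl-protected enone F7, and K2CO3/MeOH removes the O-silyl group to return 10.

**Further compounds**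
F1 | step 13 | 2-{(3S)-3-{[tert-butyl(dimethyl)silyl]oxy}-4-[(2R)-3,3-dimethyloxiran-2-yl]but-1-en-2-yl}-4,4,5,5-tetramethyl-1,3,2-dioxaborolane | CC1(C)OB(OC1(C)C)C(=C)[C@@H](O[Si](C)(C)C(C)(C)C)C[C@H]1OC1(C)C
F2 | step 5 | (4S)-4-{[tert-butyl(dimethyl)silyl]oxy}-2-methylcyclohex-2-en-1-one | CC1=C[C@@H](O[Si](C)(C)C(C)(C)C)CCC1=O
F3 | step 5 | (1R,4S)-4-{[tert-butyl(dimethyl)silyl]oxy}-2-methylcyclohex-2-en-1-ol (1,4-cis) | C1[C@H](O[Si](C)(C)C(C)(C)C)C=C(C)[C@H](O)C1
F4 | step 5 | (5S)-5-{[tert-butyl(dimethyl)silyl]oxy}-1-methyl-7-oxabicyclo[4.1.0]heptan-2-ol with hydroxyl, silyloxy group and epoxide oxygen all on one face | C1[C@H](O[Si](C)(C)C(C)(C)C)[C@@H]2O[C@]2(C)[C@H](O)C1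
F5 | step 5 | (1S,5S,6S)-5-{[tert-butyl(dimethyl)silyl]oxy}-1-methyl-7-oxabicyclo[4.1.0]heptan-2-one | O=C1CC[C@H](O[Si](C)(C)C(C)(C)C)[C@@H]2O[C@]12C
F6 | step 6 | bis(trimethylsilyl) derivative of 7 (trimethylsilyl enol ether of the ketone toward its CH2, trimethylsilyl ether of the hydroxyl) | C1[C@H](O[Si](C)(C)C)[C@@H]2O[C@]2(C)C(O[Si](C)(C)C)=C1
F7 | step 6 | (1S,5S,6S)-1-methyl-5-[(trimethylsilyl)oxy]-7-oxabicyclo[4.1.0]hept-3-en-2-one | O=C1C=C[C@H](O[Si](C)(C)C)[C@@H]2O[C@]12C
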